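**Assumption:** the (S,S)- or (R,R)-IDPi enantiomer that gives carbonate 4 as (4aR,8aS) is used, and farnesol is the (2E,6E) isomer. Preluffariellolide A is the C25 monocycle from geranylfarnesol: an all-E farnesyl-type chain joined through C12–C13 to a trans-configured 2-substituted 1,3,3-trimethylcyclohexan-1-ol. In that ring the C15 methyl is axial, the OH is equatorial and the C13 chain is equatorial.

## Retrosynthetic overview
1. Disconnect C12–C13 (sp3–sp3) by a Cu-catalysed Grignard/allylic-bromide coupling. The pieces are a cyclogeranyl-type CH2–MgX (ring) and an E-12-bromofarnesyl silyl ether (chain).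
2. The chain comes from farnesol by E-selective SeO2 oxidation of the terminal E-methyl, which keeps the two commercial E-olefins intact.
3. The only ring is formed once, with both stereocenters set together. An organocatalytic enantioselective protonative monocyclization of geranyl tert-butyl carbonate is terminated by the carbonate C=O, giving a trans-fused cyclic carbonate.
4. LiAlH4 reveals the 1,3-diol. The primary alcohol is converted to the iodide and the tertiary alcohol is protected, giving the Grignard precursor.

## Route

**Step 1**
Reactants: 1 (2E)-geraniol; 2 di-tert-butyl dicarbonate (Boc2O)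
Product: 3 geranyl tert-butyl carbonate
Conditions: Boc2O, DMAP (cat.), CH2Cl2, 0 °C → rt
Reagents that add atoms: Boc2O (2), CC(C)(C)OC(=O)OC(=O)OC(C)(C)C (supplies the CO2tBu group)
Why: DMAP-catalysed O-acylation, a standard carbonate formation. The allylic carbonate is the nucleophilic terminator for step 2 and later becomes the C13 oxygen.

**Step 2**
Reactants: 3
Product: 4 (4aR,8aS)-5,5,8a-trimethylhexahydro-4H-1,3-benzodioxin-2-one, plus isobutene
Conditions: chiral IDPi (5 mol %), cyclohexane/CH2Cl2 9:1, 4 Å MS, –30 °C, 72 h
Reagents that add atoms: none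
Why: Proposed new method: the confined IDPi protonates the terminal trisubstituted alkene at C18, and the chair-like (E)-1,5-diene transition state closes the C14–C19 bond. This sets C14 and the C15 cation, whose methyl is axial, and the carbonate C=O then captures C15 from the equatorial trajectory to form a trans-fused 1,3-dioxan-2-ylium. Loss of t-Bu+ as isobutene gives the neutral cyclic carbonate and regenerates the acid. The closest known reactions are chiral Brønsted-acid-catalysed polyene and homofarnesol cyclizations and carbonyl/carbonate-terminated cation–olefin cyclizations. A chiral Brønsted acid has not been shown to do the asymmetric carbonate-terminated monocyclization of a geranyl carbonate, and this one step makes the ring and both stereocenters.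

**Step 3**
Reactants: 4
Product: 5 (1S,2R)-2-(hydroxymethyl)-1,3,3-trimethylcyclohexan-1-ol
Conditions: LiAlH4, THF, 0 °C → rt
Reagents that add atoms: none (hydride only)
Why: Hydride attacks the carbonyl and opens the carbonate to the diol plus MeOH. Both C–O bonds at the stereocenters are untouched, so no stereocenter is scrambled.

**Step 4**
Reactants: 5
Product: 6 (1S,2S)-2-(iodomethyl)-1,3,3-trimethylcyclohexan-1-ol
Conditions: PPh3, I2, imidazole, toluene, 80 °C
Reagents that add atoms: I2, II
Why: Appel–Garegg iodination is an SN2 at the primary carbon. The tertiary alcohol does not react, and no stereocenter is involved.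

**Step 5**
Reactants: 6
Product: 7 (1S,2S)-1-(triethylsilyloxy)-2-(iodomethyl)-1,3,3-trimethylcyclohexane
Conditions: TESOTf, 2,6-lutidine, CH2Cl2, –20 °C
Reagents that add atoms: TESOTf, CC[Si](CC)(CC)OS(=O)(=O)C(F)(F)F
Why: Silylating the tertiary OH makes the iodide compatible with Grignard formation in step 9.

**Step 6**
Reactants: 8 (2E,6E)-farnesol
Product: 9 farnesyl TBS ether
Conditions: TBSCl, imidazole, DMF, rt
Reagents that add atoms: TBSCl, CC(C)(C)[Si](C)(C)Cl
Why: A standard silyl protection that also deactivates the C2=C3 olefin toward SeO2.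

**Step 7**
Reactants: 9
Product: 10 (2E,6E,10E)-12-(TBS-oxy)-2,6,10-trimethyldodeca-2,6,10-trien-1-ol (12-hydroxyfarnesyl TBS ether)
Conditions: SeO2 (10 mol %), t-BuOOH, salicylic acid (cat.), CH2Cl2, 0 °C → rt
Reagents that add atoms: t-BuOOH, CC(C)(C)OO; SeO2, O=[Se]=O (both are sources of the new OH oxygen)
Why: Umbreit–Sharpless allylic oxidation (ene reaction followed by [2,3]-shift) occurs at the most electron-rich terminal olefin. It takes the methyl trans to the chain, giving the E-allylic alcohol, which matches the C10=C11 geometry of the target.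

**Step 8**
Reactants: 10
Product: 11 tert-butyl{[(2E,6E,10E)-12-bromo-3,7,11-trimethyldodeca-2,6,10-trien-1-yl]oxy}dimethylsilane
Conditions: CBr4, PPh3, CH2Cl2, 0 °C
Reagents that add atoms: CBr4, BrC(Br)(Br)Br
Why: Appel bromination proceeds by SN2 at the primary allylic carbon and leaves the olefin geometry unchanged.

**Step 9**
Reactants: 7 and 11
Product: 12 TBS/TES-protected preluffariellolide A
Conditions: (i) 7, Mg turnings, 1,2-dibromoethane (cat.), THF, 50 °C → RMgI; (ii) 11, Li2CuCl4 (5 mol %), THF, –30 → 0 °C
Reagents that add atoms: none
Why: Cu-catalysed SN2 (α-selective) allylic alkylation of an alkyl Grignard with a primary allylic bromide forms the C12–C13 bond with retention of all olefin geometries. The ring stereocenters are not involved.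

**Step 10**
Reactants: 12
Product: 13 preluffariellolide A
Conditions: TBAF, THF, rt
Reagents that add atoms: none
Why: Fluoride removes both silyl ethers under basic conditions, so the tertiary alcohol and the trisubstituted olefins are not exposed to acid.

## Compound list
1 | (2E)-geraniol | C/C(=C\CO)CCC=C(C)C | starting material
2 | di-tert-butyl dicarbonate | CC(C)(C)OC(=O)OC(=O)OC(C)(C)C | starting material
3 | geranyl tert-butyl carbonate | C/C(=C\COC(=O)OC(C)(C)C)CCC=C(C)C | intermediate
4 | (4aR,8aS)-5,5,8a-trimethylhexahydro-4H-1,3-benzodioxin-2-one | O=C1OC[C@H]2C(C)(C)CCC[C@]2(C)O1 | intermediate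
5 | (1S,2R)-2-(hydroxymethyl)-1,3,3-trimethylcyclohexan-1-ol | OC[C@H]1C(C)(C)CCC[C@]1(C)O | intermediate
6 | (1S,2S)-2-(iodomethyl)-1,3,3-trimethylcyclohexan-1-ol | IC[C@H]1C(C)(C)CCC[C@]1(C)O | intermediate
7 | (1S,2S)-1-(triethylsilyloxy)-2-(iodomethyl)-1,3,3-trimethylcyclohexane | IC[C@H]1C(C)(C)CCC[C@]1(C)O[Si](CC)(CC)CC | intermediate
8 | (2E,6E)-farnesol | C/C(=C\CO)CC/C=C(\C)CCC=C(C)C | starting material
9 | farnesyl TBS ether | C/C(=C\CO[Si](C)(C)C(C)(C)C)CC/C=C(\C)CCC=C(C)C | intermediate
10 | 12-hydroxyfarnesyl TBS ether | OC/C(C)=C/CC/C(C)=C/CC/C(C)=C/CO[Si](C)(C)C(C)(C)C | intermediate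
11 | 12-bromofarnesyl TBS ether | BrC/C(C)=C/CC/C(C)=C/CC/C(C)=C/CO[Si](C)(C)C(C)(C)C | intermediate
12 | protected preluffariellolide A | CC(C)(C)[Si](C)(C)OC/C=C(\C)CC/C=C(\C)CC/C=C(\C)CC[C@H]1C(C)(C)CCC[C@]1(C)O[Si](CC)(CC)CC | intermediate
13 | preluffariellolide A | C/C(=C\CO)CC/C=C(\C)CC/C=C(\C)CC[C@H]1C(C)(C)CCC[C@]1(C)O | target

**Total steps:** 10. **Longest linear sequence:** 7 (geraniol → 3 → 4 → 5 → 6 → 7 → 12 → 13).

## Three steps most likely to fail
1. **Step 2 (proposed new IDPi cyclization).** The carbonate may lose t-Bu+ or ionize allylically before the alkene is protonated, or the ee may be low.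
   - Fallback (known chemistry): do a racemic SnCl4- or TfOH-mediated carbonate-terminated cyclization of 3 to (±)-4, reduce to (±)-5, and resolve by CAL-B kinetic acetylation of the primary OH or by preparative chiral SFC.
2. **Step 7 (SeO2 terminal-methyl oxidation).** Yield is modest, and over-oxidation to the aldehyde or oxidation at other olefins can occur.
   - Fallback: build the E-12-OH fragment by olefination instead. Convert 9 to the terminal epoxide (NBS/H2O, then K2CO3), cleave it to the C10 aldehyde (H5IO6), run an HWE with triethyl 2-phosphonopropionate (E >95:5), and reduce the ester with DIBAL.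
3. **Step 9 (Grignard formation and coupling from the hindered neopentyl-like iodide).** Mg insertion may be sluggish, and Wurtz coupling or SN2′ attack may compete.
   - Fallback: skip the organometallic. Use Ni-catalysed cross-electrophile coupling (NiBr2·diglyme/bipyridine, Zn, DMA) of iodide 6 or 7 with bromide 11.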